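**Plan**

- Numbering is that of labdane: ring A = C1–C5 and C10, ring B = C5–C10, C17 on C8, C18 (methyl) and C19 (CH2O) on C4, C20 on C10, side chain C11–C16 on C9; α is the face opposite C20.
- Retrosynthesis: cut the C19–O angelate and the C12–C13 bond (sp3–sp2 coupling with a Z-iodoenoate), then C4–C18 (enolate methylation). The C4–C5 bond of ring A is then traced back to a C19–C5 bond, so ring A comes from a seven-membered ketone that holds C19 in the ring between C4 and C5. Last cuts are C9–C10 (cation–olefin closure of ring B on an enone) and C5–C6 (Negishi coupling).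
- Forward: the chain and a cycloheptenone are joined, ring B is closed on the enone β-carbon C10, the seven-membered ring is contracted to ring A, and then C18, the side chain, the angelate and the free acid follow.
- Enabling feature: C4 is a quaternary ring-A carbon bearing an exocyclic carbon at the carboxyl level (C19) next to the ring-fusion carbon C5, which is the retron of a Wolff ring contraction. As a ring carbonyl, C19 first activates C10 for ring-B closure, then leaves C4 as the only α-methylene for diazo transfer, and ends as the ester whose enolate is methylated.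
- Stereochemistry: C9, C10 and the absolute sense come from a chair-like cyclisation under a chiral acid; C5 from protonation anti to C20, kept through the 1,2-shift; C4 from α-face methylation (C19 axial, cis to C20); 13Z from a stereoretentive coupling; the angelate geometry from angelic acid.

Key step: step 8

Remark: 1, 2, 7, 21, 23 and 27 are taken as catalogue compounds.

Step 1
Reactants: 1 tert-butyl(but-3-yn-1-yloxy)dimethylsilane; 2 oxirane
Product: 4 (E)-6-(tert-butyldimethylsilyloxy)-4-methylhex-3-en-1-ol, via alkenylalane 3 (not isolated)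
Conditions: Me3Al, Cp2ZrCl2 (20 mol %), CH2Cl2, 0 → 23 °C; then n-BuLi, THF/hexane, −30 °C; 2, −30 → 0 °C
Reagents that add atoms: trimethylaluminium, C[Al](C)C
Why: Zirconium-catalysed Negishi carboalumination adds methyl and aluminium syn and regioselectively across the terminal alkyne, and the derived alanate opens oxirane with retention at the alkenyl carbon, so the E-trisubstituted C8=C9 alkene (C7 trans to C11) should be fixed here.

Step 2
Reactants: 4 (E)-6-(tert-butyldimethylsilyloxy)-4-methylhex-3-en-1-ol
Product: 5 (E)-tert-butyl[(6-chloro-3-methylhex-3-en-1-yl)oxy]dimethylsilane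
Conditions: PPh3, N-chlorosuccinimide, CH2Cl2, 0 → 23 °C
Reagents that add atoms: N-chlorosuccinimide, O=C1CCC(=O)N1Cl
Why: Appel-type SN2 chlorination of the primary alcohol through its alkoxyphosphonium salt should leave the silyl ether and the alkene untouched.

Step 3
Reactants: 5 (E)-tert-butyl[(6-chloro-3-methylhex-3-en-1-yl)oxy]dimethylsilane
Product: 6 (E)-1-bromo-6-chloro-3-methylhex-3-ene
Conditions: PPh3, Br2, CH2Cl2, 0 → 23 °C
Reagents that add atoms: bromine, BrBr
Why: Dibromotriphenylphosphorane converts a primary silyl ether directly into the bromide (silyl ether cleavage–bromination), and the primary chloride is inert to it.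

Step 4
Reactants: 7 3-methylcyclohept-2-en-1-one
Product: 9 2-bromo-3-methylcyclohept-2-en-1-one, via dibromoketone 8 (not isolated)
Conditions: Br2, CH2Cl2, 0 °C; then Et3N, 0 → 23 °C
Reagents that add atoms: bromine, BrBr
Why: Bromine addition to the enone followed by amine-induced loss of HBr (bromination–dehydrobromination) is the standard entry to α-bromoenones.

Step 5
Reactants: 6 (E)-1-bromo-6-chloro-3-methylhex-3-ene; 9 2-bromo-3-methylcyclohept-2-en-1-one
Product: 11 2-[(E)-6-chloro-3-methylhex-3-en-1-yl]-3-methylcyclohept-2-en-1-one, via alkylzinc bromide 10 (not isolated)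
Conditions: 6, Zn, LiCl, THF, 50 °C; then 9, PdCl2(dppf) (3 mol %), THF, 23 → 40 °C
Reagents that add atoms: none
Why: Zinc inserts into the primary C–Br bond but not the C–Cl bond, and Negishi coupling of the alkylzinc with the activated vinyl bromide (oxidative addition to zerovalent palladium) should form the C5–C6 bond.

Step 6
Reactants: 11 2-[(E)-6-chloro-3-methylhex-3-en-1-yl]-3-methylcyclohept-2-en-1-one
Product: 12 trans-fused A-homo ketone (1-(2-chloroethyl)-2,9a-dimethyl-1,4,4a,6,7,8,9,9a-octahydro-5H-benzo[7]annulen-5-one; 5α-H; 9α-H; 10β-CH3; C19 is the ring carbonyl)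
Conditions: chiral IDPi Brønsted acid (5 mol %), (CF3)3COH/CHCl3, −40 → −20 °C
Reagents that add atoms: none
Why: Proposed new method: the confined chiral acid protonates the enone oxygen to a 1-hydroxyallyl cation held as a contact ion pair with the chiral imidodiphosphorimidate anion; the E-configured C8=C9 alkene attacks the β-carbon C10 through a chair-like six-membered transition state (C11 equatorial, so H-9 and C20 end anti); the tertiary C8 cation loses the axial H-7 to the anion, giving the C7=C8 alkene and returning the proton; the dienol is protonated at C5 from the face opposite the axial C20 methyl, giving the trans ring fusion, which is also the expected thermodynamic epimer; the catalyst antipode that leads to the drawn enantiomer is to be selected by a screen; the closest known reaction types are the acid-mediated cyclisation of 2-(alk-3-enyl)-3-methylcycloalk-2-enones to angularly methylated bicyclic ketones and the asymmetric Nazarov and polyene cyclisations catalysed by the same class of acid, in which a protonated enone or alkene reacts inside the chiral anion pocket.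

Step 7
Reactants: 12 trans-fused A-homo ketone
Product: 14 6-diazo derivative of 12 (diazo group on C4), via trifluoroacetyl ketone 13 (not isolated)
Conditions: LiN(SiMe3)2, THF, −78 °C; CF3CO2CH2CF3; then MsN3, Et3N, H2O, MeCN, 23 °C
Reagents that add atoms: methanesulfonyl azide, CS(=O)(=O)N=[N+]=[N-]
Why: Kinetic deprotonation should occur at the C4 methylene and not at the hindered C5 methine, and Claisen trifluoroacetylation followed by detrifluoroacetylative (Regitz-type) diazo transfer delivers the α-diazo ketone without touching C5.

Step 8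
Reactants: 14 6-diazo derivative of 12
Product: 16 methyl 5-(2-chloroethyl)-4a,6-dimethyl-1,2,3,4,4a,5,8,8a-octahydronaphthalene-1-carboxylate (C4 epimers), via ketene 15 (not isolated)
Conditions: hν (365 nm), MeOH, 23 °C
Reagents that add atoms: methanol, CO
Why: Excitation of the ring-locked s-cis α-diazo ketone expels N2 with concerted 1,2-shift of C5 from the carbonyl carbon C19 to the diazo carbon C4 (Wolff rearrangement), so the seven-membered ring loses C19 and becomes six-membered ring A carrying C19 as an exocyclic ketene, which methanol traps as the methyl ester. The closest known reaction type is the photochemical Wolff ring contraction of 2-diazocycloalkanones to cycloalkanecarboxylates. Ring A is closed not by cyclisation but by ring contraction through a 1,2-alkyl shift, and ring B is untouched. The migrating carbon C5 keeps its configuration, so the trans ring fusion from step 6 is carried into the decalin; the new stereocentre C4 arises on ketonisation of the ester enol, is not controlled and need not be, because it is planarised again in step 9. The step needs rearrangement to win over O–H insertion, 1,2-hydride shift and cyclopropanation; the ring holds the diazo ketone s-cis so that loss of N2 and migration are concerted, and the C7=C8 alkene and the chloride are remote. Regiochemistry is fixed by the substrate, since C4 is the only carbon that can carry the diazo group and C5 is the only group on C19 that can migrate.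

Step 9
Reactants: 16 methyl ester (C4 epimers)
Product: 18 methyl 5-(2-chloroethyl)-1,4a,6-trimethyl-1,2,3,4,4a,5,8,8a-octahydronaphthalene-1-carboxylate (4α-CH3; 4β-CO2CH3; 5α-H; 9α-H; 10β-CH3), via lithium ester enolate 17 (not isolated)
Conditions: LiN(i-Pr)2, THF, −78 °C; MeI, DMPU, −78 → 0 °C
Reagents that add atoms: iodomethane, CI
Why: The exocyclic ester enolate should be methylated from the α face, anti to the axial C20 methyl (equatorial attack), which places C18 equatorial and the ester carbon C19 axial and cis to C20, as is usual for C4 ester enolates of 10-methyl-trans-decalins.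

Step 10
Reactants: 18 quaternary methyl ester
Product: 19 [5-(2-chloroethyl)-1,4a,6-trimethyl-1,2,3,4,4a,5,8,8a-octahydronaphthalen-1-yl]methanol (19-hydroxy; configuration as in 18)
Conditions: i-Bu2AlH, toluene, −78 → 23 °C; aq. Rochelle salt
Reagents that add atoms: none
Why: The aluminium hydride reduces the hindered axial ester to the neopentyl alcohol and should not touch the primary chloride or the trisubstituted alkene.

Step 11
Reactants: 19 chloro alcohol
Product: 20 [5-(2-iodoethyl)-1,4a,6-trimethyl-1,2,3,4,4a,5,8,8a-octahydronaphthalen-1-yl]methanol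
Conditions: NaI, butan-2-one, 80 °C
Reagents that add atoms: sodium iodide, [Na+].[I-]
Why: Finkelstein exchange (SN2, driven by precipitation of NaCl) turns the primary chloride into the iodide needed for halogen–lithium exchange, while the neopentyl alcohol is inert.

Step 12
Reactants: 21 but-2-ynoic acid
Product: 22 (Z)-3-iodobut-2-enoic acid
Conditions: NaI, AcOH, 110 °C
Reagents that add atoms: sodium iodide, [Na+].[I-]
Why: Conjugate addition of iodide and anti protonation (hydroiodination of an ynoic acid) should give the β-iodo acid with iodine cis to the carboxyl group.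

Step 13
Reactants: 22 (Z)-3-iodobut-2-enoic acid; 23 2-(trimethylsilyl)ethan-1-ol
Product: 24 2-(trimethylsilyl)ethyl (Z)-3-iodobut-2-enoate
Conditions: DCC, DMAP (5 mol %), CH2Cl2, 0 °C
Reagents that add atoms: none
Why: Steglich esterification at low temperature should keep the Z geometry and installs an ester that fluoride removes later.

Step 14
Reactants: 20 iodo alcohol; 24 2-(trimethylsilyl)ethyl (Z)-3-iodobut-2-enoate
Product: 26 2-(trimethylsilyl)ethyl (13Z)-19-hydroxylabda-7,13-dien-15-oate, via lithium alkylborate 25 (not isolated)
Conditions: 20, t-BuLi (3.2 equiv), Et2O, −78 °C; 9-MeO-9-BBN, THF, −78 → 23 °C; then 24, PdCl2(dppf) (5 mol %), K3PO4 (aq), DMF, 23 °C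
Reagents that add atoms: none
Why: Iodine–lithium exchange (after deprotonation of the alcohol) and capture by the methoxyborane give a borate that transfers its primary alkyl group in a B-alkyl Suzuki–Miyaura coupling, which proceeds with retention at the vinyl iodide, so C12 ends cis to the ester (13Z).

Step 15
Reactants: 26 hydroxy ester; 27 angelic acid ((Z)-2-methylbut-2-enoic acid)
Product: 29 2-(trimethylsilyl)ethyl (13Z)-19-(angeloyloxy)labda-7,13-dien-15-oate, via mixed anhydride 28 (not isolated)
Conditions: 27, 2,4,6-trichlorobenzoyl chloride, Et3N, toluene, 23 °C; then 26, 80 °C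
Reagents that add atoms: none
Why: Yamaguchi-type acylation by the mixed anhydride, run without a nucleophilic amine catalyst, should esterify the primary neopentyl alcohol while avoiding Z to E isomerisation to the tiglate.

Step 16
Reactants: 29 angelate silylethyl ester
Product: 30 (13Z)-19-(angeloyloxy)labda-7,13-dien-15-oic acid (target)
Conditions: Bu4NF, THF, 0 → 23 °C; aq. NH4Cl
Reagents that add atoms: none
Why: Fluoride-induced β-elimination of the 2-(trimethylsilyl)ethyl ester frees the acid under conditions that should leave the angelate and both trisubstituted alkenes unchanged.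

**Compound list**

1 | tert-butyl(but-3-yn-1-yloxy)dimethylsilane | C#CCCO[Si](C)(C)C(C)(C)C | starting material
2 | oxirane | C1CO1 | starting material
3 | dimethyl[(E)-4-(tert-butyldimethylsilyloxy)-2-methylbut-1-en-1-yl]alane | C[Al](C)/C=C(\C)CCO[Si](C)(C)C(C)(C)C | intermediate
4 | (E)-6-(tert-butyldimethylsilyloxy)-4-methylhex-3-en-1-ol | OCC/C=C(\C)CCO[Si](C)(C)C(C)(C)C | intermediate
5 | (E)-tert-butyl[(6-chloro-3-methylhex-3-en-1-yl)oxy]dimethylsilane | ClCC/C=C(\C)CCO[Si](C)(C)C(C)(C)C | intermediate
6 | (E)-1-bromo-6-chloro-3-methylhex-3-ene | ClCC/C=C(\C)CCBr | intermediate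
7 | 3-methylcyclohept-2-en-1-one | CC1=CC(=O)CCCC1 | starting material
8 | 2,3-dibromo-3-methylcycloheptan-1-one | CC1(Br)C(Br)C(=O)CCCC1 | intermediate
9 | 2-bromo-3-methylcyclohept-2-en-1-one | CC1=C(Br)C(=O)CCCC1 | intermediate
10 | [(E)-6-chloro-3-methylhex-3-en-1-yl]zinc bromide | ClCC/C=C(\C)CC[Zn]Br | intermediate
11 | 2-[(E)-6-chloro-3-methylhex-3-en-1-yl]-3-methylcyclohept-2-en-1-one | ClCC/C=C(\C)CCC1=C(C)CCCCC1=O | intermediate
12 | trans-fused 1-(2-chloroethyl)-2,9a-dimethyl-1,4,4a,6,7,8,9,9a-octahydro-5H-benzo[7]annulen-5-one (5α-H, 9α-H, 10β-CH3) | O=C1CCCC[C@]2(C)[C@@H](CCCl)C(C)=CC[C@@H]12 | intermediate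
13 | 6-(trifluoroacetyl) derivative of 12 (acyl group on C4) | O=C1C(C(=O)C(F)(F)F)CCC[C@]2(C)[C@@H](CCCl)C(C)=CC[C@@H]12 | intermediate
14 | 6-diazo derivative of 12 (diazo group on C4) | O=C1C(=[N+]=[N-])CCC[C@]2(C)[C@@H](CCCl)C(C)=CC[C@@H]12 | intermediate
15 | ring-contracted ketene (C19 exocyclic on C4) | O=C=C1CCC[C@]2(C)[C@@H](CCCl)C(C)=CC[C@@H]12 | intermediate
16 | methyl 5-(2-chloroethyl)-4a,6-dimethyl-1,2,3,4,4a,5,8,8a-octahydronaphthalene-1-carboxylate (C4 epimers; 5α-H, 9α-H, 10β-CH3) | COC(=O)C1CCC[C@]2(C)[C@@H](CCCl)C(C)=CC[C@@H]12 | intermediate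
17 | lithium enolate of 16 | COC(O[Li])=C1CCC[C@]2(C)[C@@H](CCCl)C(C)=CC[C@@H]12 | intermediate
18 | methyl 5-(2-chloroethyl)-1,4a,6-trimethyl-1,2,3,4,4a,5,8,8a-octahydronaphthalene-1-carboxylate (4α-CH3, 4β-CO2CH3) | COC(=O)[C@@]1(C)CCC[C@]2(C)[C@@H](CCCl)C(C)=CC[C@@H]12 | intermediate
19 | [5-(2-chloroethyl)-1,4a,6-trimethyl-1,2,3,4,4a,5,8,8a-octahydronaphthalen-1-yl]methanol (19-hydroxy, C19 β) | OC[C@@]1(C)CCC[C@]2(C)[C@@H](CCCl)C(C)=CC[C@@H]12 | intermediate
20 | [5-(2-iodoethyl)-1,4a,6-trimethyl-1,2,3,4,4a,5,8,8a-octahydronaphthalen-1-yl]methanol | OC[C@@]1(C)CCC[C@]2(C)[C@@H](CCI)C(C)=CC[C@@H]12 | intermediate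
21 | but-2-ynoic acid | CC#CC(=O)O | starting material
22 | (Z)-3-iodobut-2-enoic acid | OC(=O)/C=C(/C)I | intermediate
23 | 2-(trimethylsilyl)ethan-1-ol | C[Si](C)(C)CCO | starting material
24 | 2-(trimethylsilyl)ethyl (Z)-3-iodobut-2-enoate | C[Si](C)(C)CCOC(=O)/C=C(/C)I | intermediate
25 | dilithium alkoxide/B-alkyl-B-methoxy-9-borabicyclo[3.3.1]nonane borate from 20 | [Li+].[Li+].[O-]C[C@@]1(C)CCC[C@]2(C)[C@@H](CC[B-]3(OC)C4CCCC3CCC4)C(C)=CC[C@@H]12 | intermediate
26 | 2-(trimethylsilyl)ethyl (13Z)-19-hydroxylabda-7,13-dien-15-oate | OC[C@@]1(C)CCC[C@]2(C)[C@@H](CC/C(C)=C\C(=O)OCC[Si](C)(C)C)C(C)=CC[C@@H]12 | intermediate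
27 | angelic acid, (Z)-2-methylbut-2-enoic acid | C/C=C(/C)C(=O)O | starting material
28 | angelic 2,4,6-trichlorobenzoic anhydride | C/C=C(/C)C(=O)OC(=O)c1c(Cl)cc(Cl)cc1Cl | intermediate
29 | 2-(trimethylsilyl)ethyl (13Z)-19-(angeloyloxy)labda-7,13-dien-15-oate | C/C=C(/C)C(=O)OC[C@@]1(C)CCC[C@]2(C)[C@@H](CC/C(C)=C\C(=O)OCC[Si](C)(C)C)C(C)=CC[C@@H]12 | intermediate
30 | (13Z)-19-(angeloyloxy)labda-7,13-dien-15-oic acid | C/C=C(/C)C(=O)OC[C@@]1(C)CCC[C@]2(C)[C@@H](CC/C(C)=C\C(=O)O)C(C)=CC[C@@H]12 | target

**Step count**

Total: 16 steps. Longest linear sequence: 13 steps (1, 2, 3, 5, 6, 7, 8, 9, 10, 11, 14, 15, 16); step 4 makes the bromoenone and steps 12 and 13 make the side-chain partner.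

**Steps most likely to fail**

Step 6. The chiral anion may not discriminate the two faces of the hydroxyallyl cation; the alkene may add to the carbonyl carbon instead of C10; or the C8 cation may lose a proton toward C17 or C9 instead of C7. Fallback with known chemistry: from 11 the ring is closed without chiral control by FSO3H in 2-nitropropane at −78 °C, the superacid protocol for cation–olefin cyclisation that favours loss of the ring proton to the endocyclic trisubstituted alkene. This gives 12 together with its mirror image, the enantiomer of 12 F1, and the two are separated by preparative chromatography on a chiral stationary phase. The route is rejoined at 12.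

Step 7. Enolate equilibration may epimerise C5, or acyl transfer to the hindered enolate may stay incomplete, so that diazo transfer stalls. Fallback: from 12, nitrosation of the C4 methylene with butyl nitrite and KOC(CH3)3 in t-BuOH/THF at 0 °C gives the 4-hydroxyimino ketone F2, and chloramine (aq. NH3, NaOCl, 0 °C; Forster reaction) turns the oxime into the diazo ketone. The route is rejoined at 14.

Step 15. The angeloyl group may isomerise from Z to E during the slow acylation of the hindered neopentyl alcohol. Fallback: from 26 the alcohol is esterified with 2-[bis(2,2,2-trifluoroethoxy)phosphoryl]propanoic acid (DCC, DMAP, CH2Cl2) to the phosphonate ester F3. A Still–Gennari olefination with acetaldehyde (KN(SiMe3)2, 18-crown-6, THF, −78 °C) then builds the Z-2-methylbut-2-enoate in place. The route is rejoined at 29.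

**Further compounds**

F1 | step 6 | enantiomer of 12 | O=C1CCCC[C@@]2(C)[C@H](CCCl)C(C)=CC[C@H]12
F2 | step 7 | 6-(hydroxyimino) derivative of 12 (oxime on C4) | O=C1C(=NO)CCC[C@]2(C)[C@@H](CCCl)C(C)=CC[C@@H]12
F3 | step 15 | 2-(trimethylsilyl)ethyl (13Z)-19-{2-[bis(2,2,2-trifluoroethoxy)phosphoryl]propanoyloxy}labda-7,13-dien-15-oate | CC(C(=O)OC[C@@]1(C)CCC[C@]2(C)[C@@H](CC/C(C)=C\C(=O)OCC[Si](C)(C)C)C(C)=CC[C@@H]12)P(=O)(OCC(F)(F)F)OCC(F)(F)F
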